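The seven-membered ring (C1, C5 to C10, daucane numbering) hides a cyclohepta-1,4-diene: oxygen sits on C6 and on C8/C9, C7 is an isolated CH2, and the quaternary C1 is bonded to C10. The plan therefore rests on cutting C1–C10 by a retro-Cope step to a cis-divinylcyclopropane (ring C6–C7–C8). In one operation an enantiopure cis-2-methyl-2-vinylcyclopropylzinc reagent is coupled with 2-bromo-3-methylcyclopent-2-enone and the resulting 2-(vinylcyclopropyl)enone rearranges: the seven-membered ring closes, C1 is set by chirality transfer, and the C5=C6 and C8=C9 alkenes appear exactly where oxygen is needed. C1 then directs the other five stereocentres.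

Key step: step 5

Numbering used throughout, also for the same carbon atoms in all precursors:
- C1 is the quaternary ring-fusion carbon bearing CH3.
- C2 and C3 are the CH2 groups of the five-membered ring.
- C4 is the carbinol carbon bearing isopropyl.
- C5 is the ring-fusion CH.
- C6 is the acyloxy carbon and C7 is a CH2.
- C8 is the methyl carbinol and C9 is the secondary carbinol.
- C10 is the CH2 bonded to C1.
- β is the face of the C1 methyl group and α is the opposite face.

Assumption: the dioxaborolane controller is taken to show with 2 the same sense of induction as with other allylic alcohols. If it does not, its (4S,5S) enantiomer is used. Compounds 1, 6 and 16 and the controller are taken as commercial.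

Step 1
Reactants: 1 prop-2-yn-1-ol
Product: 2 (Z)-3-iodo-2-methylprop-2-en-1-ol
Conditions: MeMgBr (3 equiv), CuI (20 mol %), THF, −20 °C to rt; then I2, −40 °C to 0 °C
Reagents that add atoms: methylmagnesium bromide C[Mg]Br; iodine II
Why: Hydroxyl-directed, copper-catalysed anti-carbomagnesiation of the magnesium alkoxide gives a five-membered oxamagnesacycle, and iodinolysis with retention leaves iodine cis to CH2OH, so only the Z alkene should form.

Step 2
Reactants: 2 (Z)-3-iodo-2-methylprop-2-en-1-ol
Product: 3 [(1R,2R)-2-iodo-1-methylcyclopropyl]methanol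
Conditions: Et2Zn, CH2I2, DME, CH2Cl2, −10 °C; then (4R,5R)-2-butyl-N,N,N',N'-tetramethyl-1,3,2-dioxaborolane-4,5-dicarboxamide (1.2 equiv) and 2, −10 °C to rt
Reagents that add atoms: diiodomethane ICI
Why: Charette asymmetric Simmons–Smith cyclopropanation, in which stereospecific syn addition of CH2 (the future C7) keeps iodine and CH2OH cis and the boron-bound chiral controller chooses the alkene face, setting C6 and C8 (both R).

Step 3
Reactants: 3 [(1R,2R)-2-iodo-1-methylcyclopropyl]methanol
Product: 4 (1R,2R)-2-iodo-1-methylcyclopropane-1-carbaldehyde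
Conditions: TEMPO (10 mol %), PhI(OAc)2, CH2Cl2, rt
Reagents that add atoms: none
Why: Oxoammonium (TEMPO) oxidation stops at the aldehyde, whose α-carbon C8 is quaternary and therefore cannot epimerise.

Step 4
Reactants: 4 (1R,2R)-2-iodo-1-methylcyclopropane-1-carbaldehyde
Product: 5 (1R,2R)-1-ethenyl-2-iodo-1-methylcyclopropane
Conditions: Ph3PCH3Br, KOt-Bu, THF, 0 °C
Reagents that add atoms: methyltriphenylphosphonium bromide C[P+](c1ccccc1)(c1ccccc1)c1ccccc1.[Br-]
Why: Wittig methylenation converts the aldehyde into the C9=C10 vinyl group without touching either ring stereocentre or the C–I bond.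

Step 5
Reactants: 5 (1R,2R)-1-ethenyl-2-iodo-1-methylcyclopropane; 6 2-bromo-3-methylcyclopent-2-en-1-one
Product: 10 (3aR)-3a,6-dimethyl-3,3a,4,7-tetrahydroazulen-1(2H)-one (dauca-5,8-dien-4-one lacking the isopropyl group), via cyclopropyllithium 7 (not isolated), via cyclopropylzinc chloride 8 (not isolated), via cis-divinylcyclopropane 9 (not isolated)
Conditions: t-BuLi (2 equiv), Et2O, −78 °C; ZnCl2, THF, −78 °C to rt; 6, Pd2(dba)3 (2.5 mol %), SPhos (10 mol %), THF, 50 °C; then toluene, 100 °C
Reagents that add atoms: none
Why: Iodine–lithium exchange, transmetalation to zinc and Negishi coupling all proceed with retention at the cyclopropyl carbon C6, so 9 is formed with the enone alkene C5=C1 and the vinyl group C9=C10 cis on the three-membered ring C6–C7–C8. On heating, 9 undergoes the divinylcyclopropane–cycloheptadiene (Cope) rearrangement, a concerted [3,3]-sigmatropic shift that makes C1–C10, breaks the strained C6–C8 bond and moves the π bonds to C5=C6 and C8=C9; the closest known reaction type is the thermal rearrangement of 2-vinylcyclopropyl-substituted cycloalkenones to hydroazulenones with an angular methyl group. The seven-membered ring is closed by ring expansion of the cyclopropane (three to seven atoms) through the endo-boat transition state, the only one that can deliver two cis ring alkenes. The single new stereocentre, quaternary C1, is controlled by chirality transfer: with C6 and C8 both R, C10 can reach only one face of the ring-locked tetrasubstituted alkene, which gives 1R while C6 and C8 become sp2. The step needs cis geometry and chemoselectivity: configurationally stable cyclopropyl metals secure the former, the mild organozinc tolerates the ketone, and the competing homodienyl hydrogen shift is excluded because the C8 methyl group is trans to the cyclopentenone. The C1 methyl group points into the boat and raises the barrier, hence the heating, but release of the cyclopropane strain should still carry the rearrangement to completion.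

Step 6
Reactants: 10 (3aR)-3a,6-dimethyl-3,3a,4,7-tetrahydroazulen-1(2H)-one
Product: 11 (1R,3aR)-3a,6-dimethyl-1-(propan-2-yl)-1,2,3,3a,4,7-hexahydroazulen-1-ol (dauca-5,8-dien-4β-ol)
Conditions: CeCl3 (dried), i-PrMgCl, THF, −78 °C to −20 °C; aq. NH4Cl
Reagents that add atoms: isopropylmagnesium chloride CC(C)[Mg]Cl
Why: Organocerium 1,2-addition, in which the weakly basic reagent adds to the hindered, enolisable enone instead of deprotonating or reducing it and should approach C4 from the α face, anti to the pseudoaxial C1 methyl group (1,3-relationship, as in 4-oxo steroids), setting the 4β-hydroxy/4α-isopropyl centre (4R).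

Step 7
Reactants: 11 dauca-5,8-dien-4β-ol
Product: 12 5β,6β-epoxydauc-8-en-4β-ol
Conditions: VO(acac)2 (5 mol %), t-BuOOH (decane), CH2Cl2, 0 °C
Reagents that add atoms: tert-butyl hydroperoxide CC(C)(C)OO
Why: Hydroxyl-directed vanadium-catalysed epoxidation, in which the C4 alkoxide carries the peroxide to the allylic C5=C6 alkene only (C8=C9 stays intact) and to its own β face only, giving two temporary centres of defined configuration.

Step 8
Reactants: 12 5β,6β-epoxydauc-8-en-4β-ol
Product: 13 (3R,3aS,4R,8aR)-6,8a-dimethyl-3-(propan-2-yl)-1,2,3,3a,4,5,8,8a-octahydroazulene-3,4-diol (dauc-8-ene-4β,6β-diol, 5α-H)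
Conditions: Cp2TiCl2 (20 mol %), Mn dust, 2,4,6-collidine·HCl, 1,4-cyclohexadiene, THF, rt
Reagents that add atoms: none
Why: Titanocene-catalysed reductive epoxide opening (Nugent–RajanBabu type), in which electron transfer from Cp2TiCl cleaves C5–O to the tertiary C5 radical and hydrogen-atom transfer should come from the α face because the β face carries the C1 methyl group, the C4 oxygen and the bulky C6 titanoxy group, which sets 5α-H and thus the trans ring fusion.

Step 9
Reactants: 13 dauc-8-ene-4β,6β-diol
Product: 14 (3R,3aR,8aR)-3-hydroxy-6,8a-dimethyl-3-(propan-2-yl)-2,3,3a,5,8,8a-hexahydroazulen-4(1H)-one (4β-hydroxydauc-8-en-6-one)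
Conditions: Dess–Martin periodinane, pyridine, CH2Cl2, 0 °C
Reagents that add atoms: none
Why: Dess–Martin oxidation takes the only secondary alcohol to the ketone under buffered, non-basic conditions that should leave C5, the tertiary aldol unit and the β,γ-alkene C8=C9 in place.

Step 10
Reactants: 14 4β-hydroxydauc-8-en-6-one
Product: 15 (3R,3aS,4S,8aR)-6,8a-dimethyl-3-(propan-2-yl)-1,2,3,3a,4,5,8,8a-octahydroazulene-3,4-diol (jaeschkeanadiol, dauc-8-ene-4β,6α-diol)
Conditions: Me4NBH(OAc)3, MeCN/AcOH (1:1), −30 °C
Reagents that add atoms: none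
Why: Evans–Saksena reduction, in which the borohydride is bound by the 4β-hydroxyl group and delivers hydride internally to the β face of the C6 carbonyl, setting the equatorial 6α-alcohol (6S, the 1,3-anti diol) that external hydride would not give.

Step 11
Reactants: 15 jaeschkeanadiol; 16 4-acetoxybenzoic acid
Product: 18 (3R,3aS,4S,8aR)-3-hydroxy-6,8a-dimethyl-3-(propan-2-yl)-1,2,3,3a,4,5,8,8a-octahydroazulen-4-yl 4-hydroxybenzoate (ferutinin), via acetoxybenzoate ester 17 (not isolated)
Conditions: DCC, DMAP, CH2Cl2, rt to 40 °C; then MeOH, K2CO3 (cat.), 0 °C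
Reagents that add atoms: none
Why: Steglich esterification acylates only the secondary C6 alcohol (the C4 alcohol is tertiary) with retention, and brief methanolysis removes the much more electrophilic aryl acetate while the hindered benzoate stays.

Step 12
Reactants: 18 ferutinin
Product: 19 8α,9α-epoxide of 18 (4β-hydroxy-8α,9α-epoxydaucan-6α-yl 4-hydroxybenzoate)
Conditions: m-CPBA, CH2Cl2, 0 °C
Reagents that add atoms: 3-chloroperoxybenzoic acid OOC(=O)c1cccc(Cl)c1
Why: Prilezhaev epoxidation of the only alkene, where in the conformationally locked trans-fused cycloheptene chair the ring body and the axial C1 methyl group lie under the β face, so that oxygen should arrive from the α face and fix the final C9–O bond (9S).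

Step 13
Reactants: 19 8α,9α-epoxide
Product: 20 (3R,3aS,4S,6S,7S,8aR)-3,6,7-trihydroxy-6,8a-dimethyl-3-(propan-2-yl)decahydroazulen-4-yl 4-hydroxybenzoate (target)
Conditions: HClO4 (cat.), THF/H2O, 0 °C to rt
Reagents that add atoms: water O
Why: Acid-catalysed epoxide hydrolysis, in which water attacks the protonated epoxide at the tertiary C8 from the β face with inversion while the C9–O bond is untouched, giving the 8β,9α trans-diol (8S,9S), and the 4β-hydroxyl group cannot compete because the C5–C4 bond is equatorial on the trans-fused seven-membered ring.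

Compound list
1 | prop-2-yn-1-ol | C#CCO | starting material
2 | (Z)-3-iodo-2-methylprop-2-en-1-ol | OC/C(C)=C\I | intermediate
3 | [(1R,2R)-2-iodo-1-methylcyclopropyl]methanol | I[C@@H]1C[C@]1(C)CO | intermediate
4 | (1R,2R)-2-iodo-1-methylcyclopropane-1-carbaldehyde | I[C@@H]1C[C@]1(C)C=O | intermediate
5 | (1R,2R)-1-ethenyl-2-iodo-1-methylcyclopropane | I[C@@H]1C[C@]1(C)C=C | intermediate
6 | 2-bromo-3-methylcyclopent-2-en-1-one | CC1=C(Br)C(=O)CC1 | starting material
7 | cis-2-ethenyl-2-methylcyclopropyllithium (configuration of 5 retained) | [Li][C@@H]1C[C@]1(C)C=C | intermediate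
8 | cis-2-ethenyl-2-methylcyclopropylzinc chloride (configuration of 5 retained) | Cl[Zn][C@@H]1C[C@]1(C)C=C | intermediate
9 | 2-[(1R,2R)-2-ethenyl-2-methylcyclopropyl]-3-methylcyclopent-2-en-1-one | O=C1CCC(C)=C1[C@@H]1C[C@]1(C)C=C | intermediate
10 | (3aR)-3a,6-dimethyl-3,3a,4,7-tetrahydroazulen-1(2H)-one | O=C1CC[C@]2(C)CC=C(C)CC=C21 | intermediate
11 | (1R,3aR)-3a,6-dimethyl-1-(propan-2-yl)-1,2,3,3a,4,7-hexahydroazulen-1-ol (dauca-5,8-dien-4β-ol) | CC(C)[C@]1(O)CC[C@]2(C)CC=C(C)CC=C21 | intermediate
12 | 5β,6β-epoxydauc-8-en-4β-ol | CC(C)[C@]1(O)CC[C@]2(C)CC=C(C)C[C@H]3O[C@]213 | intermediate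
13 | dauc-8-ene-4β,6β-diol (5α-H) | CC(C)[C@]1(O)CC[C@]2(C)CC=C(C)C[C@@H](O)[C@H]21 | intermediate
14 | 4β-hydroxydauc-8-en-6-one (5α-H) | CC(C)[C@]1(O)CC[C@]2(C)CC=C(C)CC(=O)[C@H]21 | intermediate
15 | jaeschkeanadiol (dauc-8-ene-4β,6α-diol) | CC(C)[C@]1(O)CC[C@]2(C)CC=C(C)C[C@H](O)[C@H]21 | intermediate
16 | 4-acetoxybenzoic acid | CC(=O)Oc1ccc(cc1)C(=O)O | starting material
17 | 4β-hydroxydauc-8-en-6α-yl 4-acetoxybenzoate | CC(C)[C@]1(O)CC[C@]2(C)CC=C(C)C[C@H](OC(=O)c3ccc(OC(C)=O)cc3)[C@H]21 | intermediate
18 | ferutinin (4β-hydroxydauc-8-en-6α-yl 4-hydroxybenzoate) | CC(C)[C@]1(O)CC[C@]2(C)CC=C(C)C[C@H](OC(=O)c3ccc(O)cc3)[C@H]21 | intermediate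
19 | 4β-hydroxy-8α,9α-epoxydaucan-6α-yl 4-hydroxybenzoate | CC(C)[C@]1(O)CC[C@]2(C)C[C@@H]3O[C@]3(C)C[C@H](OC(=O)c4ccc(O)cc4)[C@H]21 | intermediate
20 | (3R,3aS,4S,6S,7S,8aR)-3,6,7-trihydroxy-6,8a-dimethyl-3-(propan-2-yl)decahydroazulen-4-yl 4-hydroxybenzoate | CC(C)[C@]1(O)CC[C@]2(C)C[C@H](O)[C@@](C)(O)C[C@H](OC(=O)c3ccc(O)cc3)[C@H]21 | target

Total step count: 13. Longest linear sequence: 13 steps (from 1; compounds 6 and 16 enter as bought).

Steps most likely to fail

Step 5.
- What may go wrong: Coupling of two hindered partners may stall, so that the zinc reagent is lost by protonation or homocoupling. The inward-pointing methyl group may slow the Cope step enough for homolytic cis–trans isomerisation of the cyclopropane to erode the chirality transfer.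
- Fallback (reversed polarity, ketone masked), setting out from 6 and 5 and returning at 10: Ketalisation of 6 (ethylene glycol, p-TsOH, benzene, Dean–Stark) gives 6-bromo-7-methyl-1,4-dioxaspiro[4.4]non-6-ene F1. Bromine–lithium exchange (n-BuLi, THF, −78 °C) and trapping with i-PrOBpin gives the alkenyl pinacol boronate F2. Suzuki–Miyaura coupling of F2 with the iodocyclopropane 5 (PdCl2(dppf), K3PO4, dioxane/H2O, 90 °C, retention at the cyclopropyl carbon) gives the ketal-protected cis-divinylcyclopropane F3. This rearranges at that temperature or in toluene at 110 °C to the dienone ketal F4. PPTS in wet acetone then releases 10.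

Step 6.
- What may go wrong: Enolisation at the doubly allylic C7 or at C3, β-hydride reduction by the secondary organometallic, or poor facial selectivity at C4.
- Fallback, setting out from 10 and returning at 11: Prop-1-en-2-ylmagnesium bromide/CeCl3 (a flatter sp2 nucleophile without β-hydrogen, THF, −78 °C) gives the isopropenyl carbinol F5. Hydrogenation with RhCl(PPh3)3 (H2, 1 atm, benzene) then saturates only the 1,1-disubstituted alkene and leaves both trisubstituted ring alkenes, giving 11.

Step 8.
- What may go wrong: Slow electron transfer to the very hindered epoxide, deoxygenation back to the alkene by loss of the titanoxy group, or hydrogen delivery from the wrong face.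
- Fallback, setting out from 10 and returning at 15 (oxygen brought to C6 as boron before the isopropyl group): Copper-catalysed conjugate borylation (B2pin2, CuCl, DPEphos, NaOt-Bu cat., MeOH, THF, rt) is chemoselective for the enone and gives the 6α-boryl ketone F6. Oxidation with NaBO3·4H2O (THF/H2O) gives the 6α-hydroxy ketone F7 with retention at C6. Excess i-PrMgCl/CeCl3 (−78 °C) then adds to C4 from the α face, anti to the C5–C6 bond, giving 15.

Further compounds
F1 | step 5 | 6-bromo-7-methyl-1,4-dioxaspiro[4.4]non-6-ene | CC1=C(Br)C2(CC1)OCCO2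
F2 | step 5 | 7-methyl-6-(4,4,5,5-tetramethyl-1,3,2-dioxaborolan-2-yl)-1,4-dioxaspiro[4.4]non-6-ene | CC1=C(B2OC(C)(C)C(C)(C)O2)C2(CC1)OCCO2
F3 | step 5 | 6-[(1R,2R)-2-ethenyl-2-methylcyclopropyl]-7-methyl-1,4-dioxaspiro[4.4]non-6-ene (ethylene ketal of 9) | CC1=C([C@@H]2C[C@]2(C)C=C)C2(CC1)OCCO2
F4 | step 5 | ethylene ketal of 10 | C12(OCCO1)CC[C@]3(C)CC=C(C)CC=C23
F5 | step 6 | (1R,3aR)-3a,6-dimethyl-1-(prop-1-en-2-yl)-1,2,3,3a,4,7-hexahydroazulen-1-ol | C=C(C)[C@]1(O)CC[C@]2(C)CC=C(C)CC=C21
F6 | step 8 | trans-fused 6α-(pinacolboryl) ketone (C4 ketone, 5α-H, C8=C9 alkene) | O=C1CC[C@]2(C)CC=C(C)C[C@H](B3OC(C)(C)C(C)(C)O3)[C@H]21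
F7 | step 8 | trans-fused 6α-hydroxy ketone (C4 ketone, 5α-H, C8=C9 alkene) | O=C1CC[C@]2(C)CC=C(C)C[C@H](O)[C@H]21
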